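**Retrosynthetic overview**

1. Structural feature: ring C (C8, C9, C11, C12, C13, C14) is a chair locked by the C15–C16 bridge. C10 is its axial substituent on C9, H-12α is the axial hydrogen on the same face, and the α-oxygen on C10 (the lactone oxygen of the target) is cis to C11 across ring B. O, C10, C9, C11, C12 and H-12α can therefore form a six-membered array.
2. Key disconnection: C12–O, made by 1,5-hydrogen transfer to the C10 alkoxyl of the lactone-opened 19-dimethylamide (as 16-norketone), which closes a temporary oxolane (O, C10, C9, C11, C12). Acid then trades this ether oxygen on C10 for the 19,10-lactone and leaves 12α-OH; C16=CH2 is put on last by Wittig reaction.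
3. Precursor: the 2β,3β-diol comes from osmylation of C2=C3 on the face away from the lactone bridge. C2=C3 and C13–H come from one radical deoxygenation of the 3,13-bis(methyl oxalate) of gibberellic acid, which supplies rings A–D and C4, C5, C6, C8, C9, C10, C13.
4. Ring order: rings A–D and the lactone come with gibberellic acid; the lactone is opened (step 7), the oxolane closed (step 8), then the oxolane opened and the lactone closed again (step 9).

Key step: step 8

Remark (assumption): gibberellic acid (GA3), the bulk fermentation product, is taken as the commercially available chiral starting material, so the route is a partial synthesis from GA3. Gibberellane numbering is used, and α is the face of the 19,10-lactone bridge.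

**Route**

Step 1
Reactants: 1 gibberellic acid (GA3)
Product: 2 gibberellic acid 7-tert-butyl ester
Conditions: O-tert-butyl-N,N'-diisopropylisourea, THF–CH2Cl2, rt
Reagents that add atoms: O-tert-butyl-N,N'-diisopropylisourea, CC(C)NC(=NC(C)C)OC(C)(C)C
Why: O-alkylation of the carboxylic acid by the isourea (proton transfer, then tert-butyl transfer to the carboxylate) runs near neutrality, which spares the allylic lactone and leaves both hydroxyls free; the tert-butyl ester is chosen because it should resist the aluminium amide of step 7 and fall in the acid of step 9.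

Step 2
Reactants: 2 gibberellic acid 7-tert-butyl ester
Product: 3 3β,13-bis(methoxyoxalyloxy) derivative of 2 (bis(methyl oxalate))
Conditions: MeO2CCOCl, pyridine, DMAP (cat.), CH2Cl2, 0 °C → rt
Reagents that add atoms: methyl chlorooxoacetate, COC(=O)C(=O)Cl
Why: DMAP-catalysed acylation by the reactive acid chloride should reach both the hindered secondary 3β-OH and the tertiary bridgehead 13-OH and turn each into the half-oxalate that serves as radical leaving group in step 4.

Step 3
Reactants: 3 bis(methyl oxalate)
Product: 4 16-oxo-17-nor bis(methyl oxalate) (16-norketone)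
Conditions: O3 (1 equiv), CH2Cl2, −78 °C; PPh3, → rt
Reagents that add atoms: ozone, [O-][O+]=O
Why: Criegee ozonolysis with phosphine reduction should cleave the electron-rich exocyclic C16=C17 bond, while C1=C2, flanked by the lactone oxygen on C10 and the oxalate on C3, is hindered and inductively deactivated; cleaving at this stage leaves step 5 a single olefin and gives a ketone that tolerates the iodine(I) chemistry of step 8, which an exocyclic olefin would not.

Step 4
Reactants: 4 16-norketone bis(methyl oxalate)
Product: 5 tert-butyl 16-oxo-17-nor-2-ene 19,10-lactone (13-deoxy; 2,3-didehydro-GA9 norketone ester)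
Conditions: Bu3SnH, AIBN, PhMe, 110 °C
Reagents that add atoms: none
Why: Barton–McCombie-type radical deoxygenation of methyl oxalates (stannyl radical addition, C–O β-scission): the C13 bridgehead radical takes hydrogen with retention imposed by the cage, and the C1–C2–C3 allyl radical should take hydrogen at C1, away from the quaternary C4, as in the stannane reduction of 1-halo-2-enes of this ring system, which places the olefin at C2=C3.

Step 5
Reactants: 5 2-ene norketone tert-butyl ester
Product: 6 2β,3β-diol (GA34 16-norketone tert-butyl ester)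
Conditions: OsO4 (cat.), NMO, acetone–H2O, rt
Reagents that add atoms: osmium tetroxide, O=[Os](=O)(=O)=O; N-methylmorpholine N-oxide, C[N+]1([O-])CCOCC1
Why: Upjohn dihydroxylation: osmium tetroxide adds syn from the β face because the α face of C2=C3 lies under the 1,3-diaxial 19,10-lactone bridge, which sets C2 and C3 as the cis 2β,3β-diol; ketone, lactone and ester are inert.

Step 6
Reactants: 6 2β,3β-diol
Product: 7 2β,3β-O-isopropylidene derivative (acetonide lactone)
Conditions: 2-methoxypropene, PPTS (cat.), CH2Cl2, 0 °C
Reagents that add atoms: 2-methoxypropene, COC(C)=C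
Why: acid-catalysed acetalisation with the enol ether ties the cis-diol into a cis-fused dioxolane, so that only the C10 hydroxyl is free to form a hypoiodite in step 8; the mild catalyst should leave the tert-butyl ester intact.

Step 7
Reactants: 7 acetonide lactone
Product: 8 10α-hydroxy 19-(N,N-dimethyl)amide (2β,3β-acetonide; 7-tert-butyl ester; 16-norketone)
Conditions: Me2AlNMe2 (stock solution), PhMe–CH2Cl2, 45 °C; aq. Rochelle salt, 0 °C; used without delay
Reagents that add atoms: dimethylaluminium dimethylamide, C[Al](C)N(C)C
Why: Weinreb-type aminolysis: aluminium activates the γ-lactone carbonyl and transfers the dimethylamido group, the tertiary C10 oxygen leaves as its aluminium alkoxide with C10 untouched (acyl–oxygen cleavage), the hindered tert-butyl ester should not react, and the C16 ketone is at most masked reversibly (hemiaminal or enamine) until the neutral aqueous work-up.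

Step 8
Reactants: 8 10α-hydroxy 19-dimethylamide
Product: 10 10α,12α-ether (oxolane) 19-dimethylamide, via C10 hypoiodite 9 (not isolated)
Conditions: PhI(OAc)2, I2, cyclohexane (degassed), hν (visible), rt
Reagents that add atoms: none
Why: Acetyl hypoiodite turns the tertiary C10–OH into hypoiodite 9, light homolyses its O–I bond, the C10 alkoxyl takes the axial H-12α through a six-membered chair-like transition state (O, C10, C9, C11, C12, H), and the C12 radical is iodinated on its open β face and then displaced with inversion (or oxidised further and captured) by the same oxygen. The closest known reaction type is the hypoiodite remote functionalisation of alcohols to tetrahydrofurans, which is established for tertiary alcohols that hold a syn-axial δ-C–H bond. The oxolane (O, C10, C9, C11, C12) closes by C12–O bond formation in a 5-exo-tet sense at the oxidised C12. C12 is the only new stereocentre and is fixed by the tether, since the oxygen sits on the α face of C10 and can bridge only to the axial α position of C12. The step needs transfer of H-12α to outrun transfer of the axial hydrogen on C14, β-scission of a C10–C bond and abstraction of H-3α: the C10–O bond is cis to C11 across the C9–C10 bond of ring B and so points over C12 and away from C14, the ring-A chair keeps H-3α equatorial and remote, H-2α and the C11 hydrogens are only 1,4-related, and C19 carries no hydrogen.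

Step 9
Reactants: 10 10α,12α-ether 19-dimethylamide
Product: 13 GA49 16-norketone (2β,3β,12α-trihydroxy-16-oxo-17-nor 19,10-lactone 7-acid), via deprotected ether amide 11 (not isolated), via iminium lactone trifluoroacetate 12 (not isolated)
Conditions: TFA–H2O (9:1), rt → 45 °C; then MeOH–H2O, rt (solvolysis of any trifluoroacetates)
Reagents that add atoms: water, O
Why: specific-acid SN1 ether cleavage with neighbouring-group capture: the oxolane oxygen is protonated, the tertiary C10–O bond ionises, the 1,3-diaxial amide oxygen on C4 captures the C10 cation from the α face (the only face on which the five-membered ring can close, so C10 regains its configuration) and water hydrolyses the iminium lactone irreversibly with loss of dimethylamine, while the C12–O bond is never broken and tert-butyl ester and acetonide fall in the same medium; the step is placed before the methylenation because a 16-ketone survives this acid and a 16-ene would not.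

Step 10
Reactants: 13 GA49 16-norketone
Product: 16 GA49 (the target gibberellin; 2β,3β,12α-trihydroxy 16-ene 19,10-lactone 7-acid), via persilylated norketone 14 (not isolated), via persilylated GA49 15 (not isolated)
Conditions: BSA, THF, 50 °C, evaporate; Ph3PCH3Br, KHMDS, THF, 0 °C → rt; citric acid, MeOH–H2O (pH 3), rt
Reagents that add atoms: methyltriphenylphosphonium bromide, C[P+](c1ccccc1)(c1ccccc1)c1ccccc1.[Br-] (as its ylide, C=P(c1ccccc1)(c1ccccc1)c1ccccc1)
Why: Wittig methylenation of the hindered bicyclic C16 ketone; transient trimethylsilylation of the three hydroxyls and the acid keeps the 3β-oxygen from becoming an alkoxide (no retro-aldol epimerisation at C3 next to the lactone carbonyl), and the mild acidic work-up should remove the silyl groups without touching the new exocyclic olefin.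

**Compound list**

1 | gibberellic acid (GA3) | C=C1C[C@]23C[C@@]1(O)CC[C@H]2[C@@]12C=C[C@H](O)[C@@](C)(C(=O)O1)[C@H]2[C@@H]3C(=O)O | starting material
2 | gibberellic acid 7-tert-butyl ester | C=C1C[C@]23C[C@@]1(O)CC[C@H]2[C@@]12C=C[C@H](O)[C@@](C)(C(=O)O1)[C@H]2[C@@H]3C(=O)OC(C)(C)C | intermediate
3 | 3β,13-bis(methoxyoxalyloxy) derivative of 2 | C=C1C[C@]23C[C@@]1(OC(=O)C(=O)OC)CC[C@H]2[C@@]12C=C[C@H](OC(=O)C(=O)OC)[C@@](C)(C(=O)O1)[C@H]2[C@@H]3C(=O)OC(C)(C)C | intermediate
4 | 16-oxo-17-nor bis(methyl oxalate) | O=C1C[C@]23C[C@@]1(OC(=O)C(=O)OC)CC[C@H]2[C@@]12C=C[C@H](OC(=O)C(=O)OC)[C@@](C)(C(=O)O1)[C@H]2[C@@H]3C(=O)OC(C)(C)C | intermediate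
5 | tert-butyl 16-oxo-17-nor-2-ene 19,10-lactone (13-deoxy) | O=C1C[C@]23C[C@H]1CC[C@H]2[C@@]12CC=C[C@@](C)(C(=O)O1)[C@H]2[C@@H]3C(=O)OC(C)(C)C | intermediate
6 | 2β,3β-diol (GA34 16-norketone tert-butyl ester) | O=C1C[C@]23C[C@H]1CC[C@H]2[C@@]12C[C@H](O)[C@H](O)[C@@](C)(C(=O)O1)[C@H]2[C@@H]3C(=O)OC(C)(C)C | intermediate
7 | 2β,3β-acetonide of 6 | O=C1C[C@]23C[C@H]1CC[C@H]2[C@@]12C[C@@H]4OC(C)(C)O[C@@H]4[C@@](C)(C(=O)O1)[C@H]2[C@@H]3C(=O)OC(C)(C)C | intermediate
8 | 10α-hydroxy 19-(N,N-dimethyl)amide (acetonide, tert-butyl ester, 16-norketone) | O=C1C[C@]23C[C@H]1CC[C@H]2[C@]2(O)C[C@@H]4OC(C)(C)O[C@@H]4[C@@](C)(C(=O)N(C)C)[C@H]2[C@@H]3C(=O)OC(C)(C)C | intermediate (key-step precursor)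
9 | C10 hypoiodite of 8 | O=C1C[C@]23C[C@H]1CC[C@H]2[C@]2(OI)C[C@@H]4OC(C)(C)O[C@@H]4[C@@](C)(C(=O)N(C)C)[C@H]2[C@@H]3C(=O)OC(C)(C)C | intermediate (not isolated)
10 | 10α,12α-ether 19-dimethylamide (acetonide, tert-butyl ester, 16-norketone) | O=C1C[C@]23C[C@H]1[C@@H]5C[C@H]2[C@]2(O5)C[C@@H]4OC(C)(C)O[C@@H]4[C@@](C)(C(=O)N(C)C)[C@H]2[C@@H]3C(=O)OC(C)(C)C | intermediate (key-step product)
11 | 10α,12α-ether 19-dimethylamide 2β,3β-diol 7-acid | O=C1C[C@]23C[C@H]1[C@@H]5C[C@H]2[C@]2(O5)C[C@H](O)[C@H](O)[C@@](C)(C(=O)N(C)C)[C@H]2[C@@H]3C(=O)O | intermediate (not isolated)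
12 | 19,10-(N,N-dimethyliminium) lactone trifluoroacetate, 12α-OH free | O=C1C[C@]23C[C@H]1[C@@H](O)C[C@H]2[C@@]12C[C@H](O)[C@H](O)[C@@](C)(C(=[N+](C)C)O1)[C@H]2[C@@H]3C(=O)O.[O-]C(=O)C(F)(F)F | intermediate (not isolated)
13 | GA49 16-norketone | O=C1C[C@]23C[C@H]1[C@@H](O)C[C@H]2[C@@]12C[C@H](O)[C@H](O)[C@@](C)(C(=O)O1)[C@H]2[C@@H]3C(=O)O | intermediate
14 | 2,3,12-tris(trimethylsilyl) ether trimethylsilyl ester of 13 | O=C1C[C@]23C[C@H]1[C@@H](O[Si](C)(C)C)C[C@H]2[C@@]12C[C@H](O[Si](C)(C)C)[C@H](O[Si](C)(C)C)[C@@](C)(C(=O)O1)[C@H]2[C@@H]3C(=O)O[Si](C)(C)C | intermediate (not isolated)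
15 | 2,3,12-tris(trimethylsilyl) ether trimethylsilyl ester of GA49 | C=C1C[C@]23C[C@H]1[C@@H](O[Si](C)(C)C)C[C@H]2[C@@]12C[C@H](O[Si](C)(C)C)[C@H](O[Si](C)(C)C)[C@@](C)(C(=O)O1)[C@H]2[C@@H]3C(=O)O[Si](C)(C)C | intermediate (not isolated)
16 | GA49 (target gibberellin) | C=C1C[C@]23C[C@H]1[C@@H](O)C[C@H]2[C@@]12C[C@H](O)[C@H](O)[C@@](C)(C(=O)O1)[C@H]2[C@@H]3C(=O)O | target

**Step count and risks**

Total step count: 10. Longest linear sequence: 10 steps (1 → 16).

Steps most likely to fail:

1. Step 8 (key step). Ring B is a cyclopentane, so β-scission of a C10–C bond of the tertiary alkoxyl may outrun the 1,5-hydrogen shift, and hydrogen may instead be taken from an N-methyl group of the nearby amide. The iodine(I)/acetic acid medium may also return the hydroxy amide to the lactone with loss of dimethylamine, or eliminate an oxidised C12 to the 11-ene. Fallback (sets out from 8, comes back at 16): Barton nitrite photolysis in place of the hypoiodite, with C12 carried as a ketone. Alcohol 8 is nitrosated (NOCl, pyridine, −30 °C) to the C10 nitrite F1. Irradiation in toluene at −30 °C, where the lower temperature favours the six-membered hydrogen transfer over fragmentation and no electrophilic iodine or acid is present, should give the C12 nitroso compound, which is isomerised in warm 2-propanol to the 12-oxime F2. Wittig methylenation with excess ylide should give the 16-methylene 12-oxime F3, buffered aqueous TiCl3 the 16-methylene 12-ketone F4, and L-Selectride at −78 °C the 16-methylene 12α-alcohol F5; hydride should arrive equatorially from the β face because the axial approach is blocked by C10. Cleavage of the tert-butyl ester (TMSOTf, 2,6-lutidine) and then 80% aqueous acetic acid at 40 °C should lead to 16. That last treatment hydrolyses the acetonide and lactonises the hydroxy amide by acyl substitution, which needs no C10 cation and should spare the olefin. In this fallback C12 is set by reagent approach to a ketone, not by the tether.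

2. Step 9. The C10 cation may be recaptured by the tethered 12-hydroxyl (internal return), so that the ether persists. It may also lose a proton from C1, C5 or C9; reprotonation of such olefins could scramble C5 or C9. Fallback (sets out from 10, comes back at 13): acetylative ether cleavage. With Ac2O and BF3·OEt2 in CH2Cl2 at 0 °C the oxolane oxygen is acetylated, so the leaving oxygen departs as an acetate that cannot return. C10–O cleavage, capture by the amide and aqueous work-up should then give the 2β,3β,12α-triacetate lactone acid F6, with the acetonide acetolysed and the tert-butyl ester cleaved. 3 M HCl in aqueous dioxane at 50 °C, which the norketone tolerates and which avoids base at C3, should remove the acetates and give 13.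

3. Step 7. Attack on the neopentyl-type lactone carbonyl may be too slow, the aluminium amide may react at the C16 ketone, or the hydroxy amide may re-close to the lactone during work-up. Fallback (sets out from 7, comes back at 13): hydroxide opening and O-methylation, with a methyl ester in the role of the amide. KOH in aqueous methanol should open the lactone to the potassium 10-hydroxy-19-carboxylate F7, the hindered tert-butyl ester surviving. Methyl iodide in DMF should give the 10-hydroxy 19-methyl ester F8, which is kept neutral and used at once. The hypoiodite conditions of step 8 should give the 10α,12α-ether 19-methyl ester F9. Aqueous TFA as in step 9, with the ester carbonyl capturing the C10 cation and losing its methyl group as methanol, should give 13.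

**Further compounds**

F1 | step 8 | C10 nitrite of 8 | O=C1C[C@]23C[C@H]1CC[C@H]2[C@]2(ON=O)C[C@@H]4OC(C)(C)O[C@@H]4[C@@](C)(C(=O)N(C)C)[C@H]2[C@@H]3C(=O)OC(C)(C)C
F2 | step 8 | 12-oxime of 8 (10α-hydroxy 19-dimethylamide, 16-ketone) | O=C1C[C@]23C[C@H]1C(=NO)C[C@H]2[C@]2(O)C[C@@H]4OC(C)(C)O[C@@H]4[C@@](C)(C(=O)N(C)C)[C@H]2[C@@H]3C(=O)OC(C)(C)C
F3 | step 8 | 16-methylene 12-oxime | C=C1C[C@]23C[C@H]1C(=NO)C[C@H]2[C@]2(O)C[C@@H]4OC(C)(C)O[C@@H]4[C@@](C)(C(=O)N(C)C)[C@H]2[C@@H]3C(=O)OC(C)(C)C
F4 | step 8 | 16-methylene 12-ketone | C=C1C[C@]23C[C@H]1C(=O)C[C@H]2[C@]2(O)C[C@@H]4OC(C)(C)O[C@@H]4[C@@](C)(C(=O)N(C)C)[C@H]2[C@@H]3C(=O)OC(C)(C)C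
F5 | step 8 | 16-methylene 12α-alcohol (10α-hydroxy 19-dimethylamide) | C=C1C[C@]23C[C@H]1[C@@H](O)C[C@H]2[C@]2(O)C[C@@H]4OC(C)(C)O[C@@H]4[C@@](C)(C(=O)N(C)C)[C@H]2[C@@H]3C(=O)OC(C)(C)C
F6 | step 9 | 2β,3β,12α-triacetate of GA49 16-norketone | O=C1C[C@]23C[C@H]1[C@@H](OC(C)=O)C[C@H]2[C@@]12C[C@H](OC(C)=O)[C@H](OC(C)=O)[C@@](C)(C(=O)O1)[C@H]2[C@@H]3C(=O)O
F7 | step 7 | potassium 10α-hydroxy-19-carboxylate (acetonide, tert-butyl ester, 16-norketone) | O=C1C[C@]23C[C@H]1CC[C@H]2[C@]2(O)C[C@@H]4OC(C)(C)O[C@@H]4[C@@](C)(C(=O)[O-])[C@H]2[C@@H]3C(=O)OC(C)(C)C.[K+]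
F8 | step 7 | 10α-hydroxy 19-methyl ester | O=C1C[C@]23C[C@H]1CC[C@H]2[C@]2(O)C[C@@H]4OC(C)(C)O[C@@H]4[C@@](C)(C(=O)OC)[C@H]2[C@@H]3C(=O)OC(C)(C)C
F9 | step 7 | 10α,12α-ether 19-methyl ester | O=C1C[C@]23C[C@H]1[C@@H]5C[C@H]2[C@]2(O5)C[C@@H]4OC(C)(C)O[C@@H]4[C@@](C)(C(=O)OC)[C@H]2[C@@H]3C(=O)OC(C)(C)C
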